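## Retrosynthetic overview
1. End game: acidolysis of two MOM ethers and one tert-butyl ester. Before that, the coumarate C–O bond is made by Mitsunobu esterification, and the terminal (E)-CH2OH by allylic C–H oxidation of a prenyl end.
2. Key disconnection: the ring O–C2 bond. A catalytic enantioselective 7-exo-trig oxa-Michael closure of a (Z)-allylic alcohol onto an aroylacrylate makes the oxepine and the only stereocentre in one step.
3. The open-chain enone comes from a B-alkyl Suzuki–Miyaura coupling of an aroylpyruvate enol triflate with a homoallyl-9-BBN made from a (Z)-dienol.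
4. The triflate comes from 2',5'-dihydroxyacetophenone and di-tert-butyl oxalate. The dienol comes from propargyl alcohol, homoprenyl bromide and vinyl bromide; an anti-carbomagnesiation fixes the future ring alkene.
5. Ring order: both arenes are bought. The oxepine is the only ring made (step 6).

Assumption: the facial preference of the new catalyst cannot be known beforehand. This tert-leucine-derived catalyst is used as the enantiomer that delivers the (R) product in a test run.

BIMP catalyst for step 6: 1-[3,5-bis(trifluoromethyl)phenyl]-3-(3,3-dimethyl-1-{[tris(4-methoxyphenyl)phosphoranylidene]amino}butan-2-yl)thiourea (configuration not encoded in the SMILES).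
SMILES: COc1ccc(cc1)P(=NCC(NC(=S)Nc1cc(cc(c1)C(F)(F)F)C(F)(F)F)C(C)(C)C)(c1ccc(OC)cc1)c1ccc(OC)cc1
It is made beforehand from the azide and P(4-MeOC6H4)3 (Staudinger reaction), is used at 10 mol %, and is not counted as a step.

## Route

Step 1
Reactants: 1 2',5'-dihydroxyacetophenone
Product: 3 2',5'-bis(methoxymethoxy)acetophenone, via disodium bis-phenoxide 2 (not isolated)
Conditions: NaH (2.5 equiv), DMF, 0 °C; MOMCl (2.6 equiv), 0 °C → rt
Reagents that add atoms: chloromethyl methyl ether (MOMCl), COCCl
Why: Williamson-type O-alkylation (acetal protection); NaH is needed because the 2'-OH is hydrogen-bonded to the ketone, and both phenols must be masked so that the ortho-phenol cannot close a chromone in step 2 or a chromanone in step 6.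

Step 2
Reactants: 3 2',5'-bis(methoxymethoxy)acetophenone; 4 di-tert-butyl oxalate (1.2 equiv)
Product: 5 sodium (2Z)-4-[2,5-bis(methoxymethoxy)phenyl]-1-tert-butoxy-1,4-dioxobut-2-en-2-olate
Conditions: NaOtBu (1.1 equiv), THF, 0 °C → rt; evaporated, triturated with hexane, dried in vacuo
Reagents that add atoms: sodium tert-butoxide, CC(C)(C)[O-].[Na+]
Why: Crossed Claisen condensation of a methyl ketone with a non-enolisable oxalate under the matching alkoxide, driven by formation of the chelated, stabilised enolate, which is collected as its salt so that the MOM groups never meet acid.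

Step 3
Reactants: 5 sodium aroylpyruvate enolate
Product: 6 tert-butyl (2Z)-4-[2,5-bis(methoxymethoxy)phenyl]-4-oxo-2-{[(trifluoromethyl)sulfonyl]oxy}but-2-enoate
Conditions: Tf2O (1.1 equiv), CH2Cl2, −78 → 0 °C
Reagents that add atoms: trifluoromethanesulfonic anhydride, O=S(=O)(OS(=O)(=O)C(F)(F)F)C(F)(F)F
Why: Enolate O-sulfonylation (enol triflate formation); aroylpyruvates react with O-electrophiles at the oxygen next to the ester, which keeps the aryl ketone conjugated, and the sodium chelate fixes the Z geometry.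

Step 4
Reactants: 7 5-bromo-2-methylpent-2-ene (2.5 equiv); 8 prop-2-yn-1-ol; 9 vinyl bromide (3 equiv, 1 M in THF)
Product: 12 (2Z)-2-(4-methylpent-3-en-1-yl)penta-2,4-dien-1-ol, via homoprenylmagnesium bromide 10 (not isolated), via oxamagnesacycle 11 (not isolated)
Conditions: Mg, THF, rt; 8, CuI (10 mol %), −10 °C → rt; then 9, Pd(PPh3)4 (5 mol %), rt → 45 °C; aqueous work-up
Reagents that add atoms: none
Why: Copper-catalysed anti-carbomagnesiation of propargyl alcohol puts the alkyl group on C-2 and magnesium on C-3 cis to CH2O in a five-membered chelate, and the Kumada–Corriu coupling then replaces magnesium by vinyl with retention, so the vinyl group ends cis to CH2OH (the Z alkene that becomes the ring alkene).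

Step 5
Reactants: 12 (Z)-dienol (1.2 equiv); 6 enol triflate
Product: 14 tert-butyl (2E)-4-[2,5-bis(methoxymethoxy)phenyl]-2-[(3Z)-4-(hydroxymethyl)-8-methylnona-3,7-dien-1-yl]-4-oxobut-2-enoate, via bis-9-BBN adduct 13 (not isolated)
Conditions: 9-BBN (2.2 equiv per 12), THF, 0 °C → rt; then 6, Pd(dppf)Cl2 (5 mol %), anhydrous powdered K3PO4 (1.5 equiv), DMF/THF, rt; pH 7 aqueous work-up
Reagents that add atoms: none
Why: 9-BBN hydroborates only the terminal vinyl group, and the B-alkyl Suzuki–Miyaura coupling replaces the triflate with retention of geometry, while the hydroxyl travels through the basic coupling as its 9-BBN borinate and so cannot add to the enone before the chiral catalyst is present.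

Step 6
Reactants: 14 open-chain hydroxy aroylacrylate
Product: 15 tert-butyl (2R)-2-{2-[2,5-bis(methoxymethoxy)phenyl]-2-oxoethyl}-6-(4-methylpent-3-en-1-yl)-2,3,4,7-tetrahydrooxepine-2-carboxylate
Conditions: BIMP catalyst (10 mol %, enantiomer as required for (R)-15), toluene (0.02 M), 4 Å molecular sieves, −20 °C, 24–72 h; filtered through silica
Reagents that add atoms: none
Why: Proposed new method: enantioselective 7-exo-trig oxa-Michael closure of a primary allylic alcohol onto the fully substituted carbon of an aroylacrylate under a bifunctional iminophosphorane–thiourea superbase; the thiourea binds the aryl ketone oxygen and lowers the LUMO, the iminophosphorane takes the O–H proton as the C–O bond forms, the Z alkene of the tether holds O and C-2 close in a cycloheptene-like transition state, attack β to the ketone wins over attack β to the ester both electronically and by ring size (seven against eight), the iminophosphonium then protonates the enolate at C-3, and the chiral pocket leaves open the Re face of C-2 (CO2tBu → C-3 → CH2 clockwise), which gives (R); the closest known reaction type is the bifunctional-organocatalyst intramolecular oxa-Michael reaction giving five- and six-membered ethers with a tertiary centre, and the seven-membered ring, the tetrasubstituted α-alkoxy ester centre and the acceptor class are new.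

Step 7
Reactants: 15 oxepine ester
Product: 16 tert-butyl (2R)-2-{2-[2,5-bis(methoxymethoxy)phenyl]-2-oxoethyl}-6-[(3E)-5-hydroxy-4-methylpent-3-en-1-yl]-2,3,4,7-tetrahydrooxepine-2-carboxylate
Conditions: SeO2 (0.3 equiv), tBuOOH (2.5 equiv, in decane), CH2Cl2, 0 °C, stopped at about 70 % conversion, 15 recycled
Reagents that add atoms: tert-butyl hydroperoxide, CC(C)(C)OO
Why: Catalytic Riley allylic oxidation (ene reaction then [2,3]-sigmatropic shift) takes the (E)-methyl of the electron-rich gem-dimethyl alkene, while the ring alkene is deactivated by its allylic oxygen, as in geranyl ethers and esters, and the ketone CH2 is untouched at 0 °C.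

Step 8
Reactants: 16 allylic alcohol; 17 (E)-4-hydroxycinnamic acid (p-coumaric acid, 1.5 equiv)
Product: 18 tert-butyl (2R)-2-{2-[2,5-bis(methoxymethoxy)phenyl]-2-oxoethyl}-6-[(3E)-5-{[(2E)-3-(4-hydroxyphenyl)prop-2-enoyl]oxy}-4-methylpent-3-en-1-yl]-2,3,4,7-tetrahydrooxepine-2-carboxylate
Conditions: PPh3 (1.2 equiv), DIAD (1.2 equiv), THF, 0 °C → rt
Reagents that add atoms: none
Why: Mitsunobu esterification engages the carboxylic acid (pKa about 4.5) and not the much less acidic phenol, so 17 is used unprotected; the primary allylic alcohol reacts by direct SN2 without transposition, and the conditions are too mild for a retro-oxa-Michael reaction.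

Step 9
Reactants: 18 protected coumarate
Product: 19 (2R)-2-[2-(2,5-dihydroxyphenyl)-2-oxoethyl]-6-[(3E)-5-{[(2E)-3-(4-hydroxyphenyl)prop-2-enoyl]oxy}-4-methylpent-3-en-1-yl]-2,3,4,7-tetrahydrooxepine-2-carboxylic acid (target)
Conditions: TFA/CH2Cl2/H2O (30:65:5), argon, 0 °C → rt, 2 h
Reagents that add atoms: none
Why: One acidolysis removes the tert-butyl ester (loss of isobutene) and hydrolyses both MOM acetals; both alkenes carry an allylic oxygen that slows protonation, neither allylic C–O bond can ionise to a tertiary cation, and the quaternary α-carboxy centre can neither ionise nor epimerise.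

## Compound list
1 | 2',5'-dihydroxyacetophenone | CC(=O)c1cc(O)ccc1O | starting material
2 | disodium 2-acetylbenzene-1,4-diolate | CC(=O)c1cc([O-])ccc1[O-].[Na+].[Na+] | intermediate
3 | 2',5'-bis(methoxymethoxy)acetophenone | CC(=O)c1cc(OCOC)ccc1OCOC | intermediate
4 | di-tert-butyl oxalate | CC(C)(C)OC(=O)C(=O)OC(C)(C)C | starting material
5 | sodium (2Z)-4-[2,5-bis(methoxymethoxy)phenyl]-1-tert-butoxy-1,4-dioxobut-2-en-2-olate | [Na+].[O-]/C(=C\C(=O)c1cc(OCOC)ccc1OCOC)C(=O)OC(C)(C)C | intermediate
6 | tert-butyl (2Z)-4-[2,5-bis(methoxymethoxy)phenyl]-4-oxo-2-(triflyloxy)but-2-enoate | O=C(/C=C(\OS(=O)(=O)C(F)(F)F)C(=O)OC(C)(C)C)c1cc(OCOC)ccc1OCOC | intermediate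
7 | 5-bromo-2-methylpent-2-ene | CC(C)=CCCBr | starting material
8 | prop-2-yn-1-ol | C#CCO | starting material
9 | vinyl bromide | C=CBr | starting material
10 | (4-methylpent-3-en-1-yl)magnesium bromide | CC(C)=CCC[Mg]Br | intermediate
11 | 4-(4-methylpent-3-en-1-yl)-2,5-dihydro-1,2-oxamagnesole | CC(C)=CCCC1=C[Mg]OC1 | intermediate
12 | (2Z)-2-(4-methylpent-3-en-1-yl)penta-2,4-dien-1-ol | OC/C(CCC=C(C)C)=C\C=C | intermediate
13 | 9-{(3Z)-4-[(9-borabicyclo[3.3.1]nonan-9-yloxy)methyl]-8-methylnona-3,7-dien-1-yl}-9-borabicyclo[3.3.1]nonane | CC(C)=CCC/C(COB1C2CCCC1CCC2)=C/CCB1C2CCCC1CCC2 | intermediate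
14 | tert-butyl (2E)-4-[2,5-bis(methoxymethoxy)phenyl]-2-[(3Z)-4-(hydroxymethyl)-8-methylnona-3,7-dien-1-yl]-4-oxobut-2-enoate | O=C(/C=C(\CC/C=C(\CO)CCC=C(C)C)C(=O)OC(C)(C)C)c1cc(OCOC)ccc1OCOC | intermediate
15 | tert-butyl (2R)-2-{2-[2,5-bis(methoxymethoxy)phenyl]-2-oxoethyl}-6-(4-methylpent-3-en-1-yl)-2,3,4,7-tetrahydrooxepine-2-carboxylate | CC(C)=CCCC1=CCC[C@@](CC(=O)c2cc(OCOC)ccc2OCOC)(C(=O)OC(C)(C)C)OC1 | intermediate
16 | tert-butyl (2R)-2-{2-[2,5-bis(methoxymethoxy)phenyl]-2-oxoethyl}-6-[(3E)-5-hydroxy-4-methylpent-3-en-1-yl]-2,3,4,7-tetrahydrooxepine-2-carboxylate | C/C(=C\CCC1=CCC[C@@](CC(=O)c2cc(OCOC)ccc2OCOC)(C(=O)OC(C)(C)C)OC1)CO | intermediate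
17 | (E)-4-hydroxycinnamic acid | OC(=O)/C=C/c1ccc(O)cc1 | starting material
18 | tert-butyl (2R)-2-{2-[2,5-bis(methoxymethoxy)phenyl]-2-oxoethyl}-6-[(3E)-5-{[(2E)-3-(4-hydroxyphenyl)prop-2-enoyl]oxy}-4-methylpent-3-en-1-yl]-2,3,4,7-tetrahydrooxepine-2-carboxylate | C/C(=C\CCC1=CCC[C@@](CC(=O)c2cc(OCOC)ccc2OCOC)(C(=O)OC(C)(C)C)OC1)COC(=O)/C=C/c1ccc(O)cc1 | intermediate
19 | CNP0602535.1, (2R)-acid | C/C(=C\CCC1=CCC[C@@](CC(=O)c2cc(O)ccc2O)(C(=O)O)OC1)COC(=O)/C=C/c1ccc(O)cc1 | target

## Count and risks
Total steps: 9. Longest linear sequence: 8 (steps 1, 2, 3, 5, 6, 7, 8, 9, from 1 to 19).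

**Step 6 (new reaction).**
- The equilibrium may be poor for a seven-membered ring with a fully substituted carbon.
- The superbase may remove a γ-proton of 14, which would deconjugate the enone and could lead to a six-membered ether.
- The ee is unknown.

The fallback uses known chemistry only. It sets out from 3, 4 and 11 and comes back at 15. But-3-enylmagnesium bromide is added once to oxalate 4 (THF, −78 °C) to give tert-butyl 2-oxohex-5-enoate F1. Ketone 3 is converted with LiN(SiMe3)2/TMSCl into its trimethylsilyl enol ether F2. A Mukaiyama aldol addition of F2 to F1 under [Cu((R,R)-tBu-box)](OTf)2 (10 mol %, CH2Cl2, −78 °C) follows, in which the ketoester chelates to divalent copper. It gives the (R)-configured aldol silyl ether F3. Aqueous citric acid in THF turns this into the tertiary alcohol F4. Magnesacycle 11 is quenched with water instead of being coupled, giving 6-methyl-2-methylidenehept-5-en-1-ol F5, and Boc2O/DMAP gives its tert-butyl carbonate F6. Pd2(dba)3/dppb (THF, 60 °C) joins F4 and F6 by decarboxylative allylic etherification to the diene ether F7. The 2-substituted allyl unit is symmetrical, so no regiochemical question arises. Ring-closing metathesis with the second-generation Hoveyda–Grubbs catalyst (CH2Cl2, 40 °C) closes the oxepine and gives 15.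

**Step 5.**
- The very electrophilic triflate 6 may be attacked by the base before it couples.
- If the borinate mask is lost, 14 could cyclise racemically in the flask.

The fallback takes the hydroxyl out of play, so that coupling and cyclisation are fully separated. It sets out from 12 and comes back at 14. TESCl/imidazole gives the dienol triethylsilyl ether F8, and 9-BBN (1.1 equiv) gives the homoallyl borane F9. Coupling with 6 can then be run under fast aqueous-base conditions (Pd(dppf)Cl2, AsPh3, aqueous Cs2CO3, DMF, rt) to give the silyl-protected enone F10. AcOH/THF/H2O at rt releases 14, and the MOM ethers and the tert-butyl ester survive.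

**Step 4.** Direct coupling of the chelated alkenylmagnesium in the presence of surplus alkyl Grignard reagent and copper may be low-yielding. The fallback inverts the polarity of the coupling. It sets out from 11 and comes back at 12. Magnesacycle 11 is quenched with I2 (THF, −40 °C) to give (2Z)-3-iodo-2-(4-methylpent-3-en-1-yl)prop-2-en-1-ol F11. After isolation this undergoes a Suzuki–Miyaura vinylation with potassium vinyltrifluoroborate (Pd(dppf)Cl2, Cs2CO3, THF/H2O, 60 °C) with retention to give 12.

Further compounds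
F1 | step 6 | tert-butyl 2-oxohex-5-enoate | C=CCCC(=O)C(=O)OC(C)(C)C
F2 | step 6 | {1-[2,5-bis(methoxymethoxy)phenyl]ethenyl}oxy(trimethyl)silane | C=C(O[Si](C)(C)C)c1cc(OCOC)ccc1OCOC
F3 | step 6 | tert-butyl (2R)-2-{2-[2,5-bis(methoxymethoxy)phenyl]-2-oxoethyl}-2-[(trimethylsilyl)oxy]hex-5-enoate | C=CCC[C@@](CC(=O)c1cc(OCOC)ccc1OCOC)(C(=O)OC(C)(C)C)O[Si](C)(C)C
F4 | step 6 | tert-butyl (2R)-2-{2-[2,5-bis(methoxymethoxy)phenyl]-2-oxoethyl}-2-hydroxyhex-5-enoate | C=CCC[C@@](CC(=O)c1cc(OCOC)ccc1OCOC)(C(=O)OC(C)(C)C)O
F5 | step 6 | 6-methyl-2-methylidenehept-5-en-1-ol | C=C(CO)CCC=C(C)C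
F6 | step 6 | tert-butyl (6-methyl-2-methylidenehept-5-en-1-yl) carbonate | C=C(COC(=O)OC(C)(C)C)CCC=C(C)C
F7 | step 6 | tert-butyl (2R)-2-{2-[2,5-bis(methoxymethoxy)phenyl]-2-oxoethyl}-2-[(6-methyl-2-methylidenehept-5-en-1-yl)oxy]hex-5-enoate | C=CCC[C@@](CC(=O)c1cc(OCOC)ccc1OCOC)(C(=O)OC(C)(C)C)OCC(=C)CCC=C(C)C
F8 | step 5 | triethyl{[(2Z)-2-(4-methylpent-3-en-1-yl)penta-2,4-dien-1-yl]oxy}silane | CC[Si](CC)(CC)OC/C(CCC=C(C)C)=C\C=C
F9 | step 5 | 9-[(3Z)-8-methyl-4-{[(triethylsilyl)oxy]methyl}nona-3,7-dien-1-yl]-9-borabicyclo[3.3.1]nonane | CC[Si](CC)(CC)OC/C(CCC=C(C)C)=C\CCB1C2CCCC1CCC2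
F10 | step 5 | tert-butyl (2E)-4-[2,5-bis(methoxymethoxy)phenyl]-2-[(3Z)-8-methyl-4-{[(triethylsilyl)oxy]methyl}nona-3,7-dien-1-yl]-4-oxobut-2-enoate | O=C(/C=C(\CC/C=C(\CO[Si](CC)(CC)CC)CCC=C(C)C)C(=O)OC(C)(C)C)c1cc(OCOC)ccc1OCOC
F11 | step 4 | (2Z)-3-iodo-2-(4-methylpent-3-en-1-yl)prop-2-en-1-ol | OC/C(CCC=C(C)C)=C\I
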